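**Numbering used below.** Ring of the target: C1 carries the side chain, C2 the tiglate, C3 is the ketone, C4 the methyl-bearing epoxide carbon, C5 the epoxide CH, C6 the CH2. Side chain: C1'(=CH2)–C2'(=O)–C3'=C4'–C5'(OH)Me2. Compound numbers are those of the steps.

## The problem

Target 21 is a single cyclohexane ring in which five of the six carbons are functionalised and four (C1, C2, C4, C5) are stereocentres. Nothing is fused to the ring except the epoxide, so the task is the order in which oxygen is placed around the ring and the way the eight-carbon chain is grown outward from C1 through a 1,1-disubstituted alkene. C1 and C2 are trans and can be set together. The epoxide oxygen must lie cis to the C1 substituent and trans to the C2 ester, a face that neither centre delivers directly (alkaline peroxide would add to a C4=C5 enone anti to the C1 group), so a temporary C3 carbinol, itself set by C1 and C2, has to relay their configuration to C4 and C5. C2 is both alpha to the ketone and esterified: it can epimerise, and the tiglate can migrate to a neighbouring hydroxyl or be cleaved by base or hydride. The epoxy ketone is sensitive to base and reducing metals, and the chain joins an alpha-methylene ketone (conjugate addition, polymerisation) to a tertiary allylic alcohol (ionisation in acid), so both ketones are best revealed last under neutral conditions. The feature that opens the route is the unit O–C2–C1–C1'=CH2, a homoallylic alcohol with hydroxyl and alkenyl group trans on a six-membered ring, which is what a type 1 carbonyl-ene closure of the citronellal kind produces. The C3 carbonyl next to C2 makes the enophile a 2-oxoaldehyde that can bind a chiral Lewis acid at two points, and the C4=C5 alkene needed for the epoxide is, in the open chain, a Z enone that holds the reacting ends together.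

## Retrosynthesis

**21 from 20.** No skeletal bond is cut; the C3 and C2' ketones are taken back to carbinols. This is preferred to oxidising C3 early because an epoxy ketone would have to survive the divalent chromium used to build the chain, and because one oxidant can then form both ketones in a single last step. Triol 20 is no simpler in skeleton but far more robust. The forward reaction must oxidise two secondary carbinols and leave the tertiary allylic alcohol, the epoxide and the tiglate alone.

**20 from 16 and 19.** The C2'–C3' bond is cut. The neighbouring cut at C1'–C2' would need a ring-bound alkenyl metal or triflate made from a ketone next to an epimerisable centre. The chosen cut leaves the ring-bound enal 16 and the five-carbon alkenyl iodide 19, which comes in one operation from alkynol 17 through stannane 18. The forward reaction needs a carbon nucleophile that adds only to the aldehyde in the presence of ester, epoxide and free hydroxyls, which points to an alkenylchromium reagent.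

**16 from 14.** The C2' oxygen is removed, returning the isopropenyl methyl group. In 14 this methyl sits on the only electron-rich alkene left, so an allylic oxidation can be site-selective (through alcohol 15). The precursor is the plain isopropenyl compound that the ring-forming step delivers.

**14 from 13 from 12.** The two epoxide C–O bonds are removed, then the C3 carbinol is returned to the ketone. A hydroxyl-directed epoxidation is chosen over a nucleophilic one because only the former places oxygen cis to the C1 group. The C3 hydroxyl must therefore be cis to C1 and trans to C2, which is the face that axial hydride delivery to enone 12 should give. This takes the ring back to a carvone-type enone.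

**12 from 10 and 11.** The ester C–O bond is cut. Acylating at this stage, when C2–OH is the only hydroxyl, avoids any later differentiation of two secondary alcohols. The forward reaction must not epimerise the alpha-ketol centre.

**10 from 9 (key).** The C1–C2 ring bond is cut as an ene reaction. Against a cut at C3–C4 or a two-bond cycloaddition disconnection, this one creates C1 and C2 together from a chain with no stereocentre, and it leaves C2–OH, the C3 ketone, the C4=C5 enone and the exo-methylene in place. Ketoaldehyde 9 is achiral and acyclic, with a single Z alkene. The forward reaction needs enantioface control at the aldehyde and a trans-selective closed transition state.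

**9 from 8 from 6.** The two carbonyls are taken back to diol 8, and the bond between the future C2 and C3 is cut to the Z enal 6 and a one-carbon nucleophile at the alcohol oxidation level. An acid-to-diazoketone homologation with dioxirane oxidation was rejected because that oxidant would also epoxidise the prenyl alkene. The forward steps must keep the Z geometry and the skipped diene.

**6 from 5 from 2 and 3; 2 from 1.** The C4=C5 alkene is cut by a Wittig disconnection to ylide 4 (from salt 2, from bromide 1) and the acetal ketone 3. Non-stabilised ylides add to alpha-oxygenated methyl ketones with the Z selectivity required here, and all three starting materials are commodity chemicals.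

## Roads not taken

**Alternative 1:** The cut is on both sides of the C2' carbonyl carbon, which would be supplied as carbon monoxide. In the forward direction the C1' alkenyl triflate A2, CO and the E stannane 18 would be coupled on zerovalent palladium (Pd(PPh3)4, LiCl) to give dienone A1, the C3 triethylsilyl ether of the C3 alcohol corresponding to 21.
- Merits: the whole cross-conjugated dienone is assembled in one step at the right oxidation level. That is better than the chosen plan, which needs an allylic oxidation, an addition and an oxidation for the same unit.
- Weak points: A2 must be made from a C1 methyl ketone by kinetic enolisation with a strong base in the presence of the tiglate and next to an epimerisable centre. After the coupling, silyl removal and C3 oxidation must be done with the fragile dienone already present. The plan also leaves ring construction and all four stereocentres unsolved.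
- Comparison: the chosen plan sets against the shorter chain assembly that its dienone appears only in the final step and that its key step solves the ring.

**Alternative 2:** The cut is at C1–C6 and C2–C3. A chiral oxazaborolidinium triflimide would catalyse the Diels–Alder addition of silyloxydiene A5 to the enone alkene of bromodienone A4, giving the endo adduct A3.
- Merits: two C–C bonds and three contiguous stereocentres in one catalytic step, and a bromoalkene ready for a carbonylative coupling. In bonds and stereocentres per key step it is better than the chosen plan.
- Weak points: C2 emerges bearing an acetyl group, so the C2–O bond needs a Baeyer–Villiger oxidation whose peracid competes for the electron-rich ring alkene, followed by acetate-to-tiglate exchange. The endo rule puts the C3 oxygen cis to C2 and trans to C1, on the face opposite to the one the epoxide must occupy, so it cannot direct the epoxidation. A4 has two electrophilic alkenes and can act as a diene itself, and A5 is acid-labile under a strong Lewis acid.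
- Comparison: the chosen plan sets against the extra bond that every ring atom of 10 is at or one step from its final oxidation state, and that the C3 carbinol face is chosen by reduction.

**Alternative 3:** The cut is at C3–C4. The Z alkenyl iodide of aldehyde A7 would add as an alkenylchromium species (CrCl2, divalent chromium, with catalytic NiCl2) to the C3 aldehyde, closing the ring to cyclohexenol A6.
- Merits: A6 is the analogue of 13 that already carries the C2' oxygen as a p-methoxybenzyl ether, and its new carbinol is the directing group for the epoxidation. Downstream it is as good as or better than the chosen plan, which pays for its plain isopropenyl group with step 10.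
- Weak points: the only stereocentre made in the ring closure (C3) is later destroyed. C1 and C2 must be set beforehand in the open chain by separate asymmetric steps, together with the Z trisubstituted iodoalkene. A7 is an alpha-acyloxy aldehyde prone to epimerisation and acyl shift, and the ring-forming step uses stoichiometric chromium.
- Comparison: the chosen plan creates the ring, C1 and C2 in one catalytic step from an achiral chain made in five steps.

Key step: step 6

Assumption (chemistry): the (R,R)-phenyl bis(oxazoline)/Cu(OTf)2 chelate is taken to expose the aldehyde face that gives the (6S) carbinol of 10, by analogy with glyoxylate-ene reactions of this type of complex; if the sense proves opposite, the (S,S) ligand is used with no other change.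

## Route

Step 1
Reactants: 1 5-bromo-2-methylpent-2-ene
Product: 2 (4-methylpent-3-en-1-yl)triphenylphosphonium bromide
Conditions: PPh3, toluene, reflux
Reagents that add atoms: triphenylphosphine, c1ccc(cc1)P(c1ccccc1)c1ccccc1
Why: SN2 quaternisation of a primary homoallylic bromide by the phosphine, the standard preparation of a Wittig salt; no stereochemistry is involved.

Step 2
Reactants: 2 (4-methylpent-3-en-1-yl)triphenylphosphonium bromide; 3 1,1-dimethoxypropan-2-one
Product: 5 (2Z)-1,1-dimethoxy-2,6-dimethylhepta-2,5-diene, via phosphorus ylide 4 (not isolated)
Conditions: KN(SiMe3)2, THF, −78 °C; then 3, −78 °C to rt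
Reagents that add atoms: none
Why: Wittig olefination; under salt-free conditions non-stabilised ylides add to alpha-oxygenated methyl ketones through the kinetic oxaphosphetane that places the alkyl chain cis to the oxygenated carbon, so the Z trisubstituted alkene should predominate.

Step 3
Reactants: 5 (2Z)-1,1-dimethoxy-2,6-dimethylhepta-2,5-diene
Product: 6 (2Z)-2,6-dimethylhepta-2,5-dienal
Conditions: 10% aq. oxalic acid on SiO2, CH2Cl2, 0 °C, short contact time
Reagents that add atoms: water, O
Why: Acetal hydrolysis through the allylic oxocarbenium ion, which is fast for a conjugated acetal; the weak heterogeneous acid and low temperature are chosen to keep the Z enal from isomerising, and the product is used at once.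

Step 4
Reactants: 6 (2Z)-2,6-dimethylhepta-2,5-dienal
Product: 8 (3Z)-3,7-dimethylocta-3,6-diene-1,2-diol (racemic), via beta-hydroxysilane 7 (not isolated)
Conditions: iPrOMe2SiCH2MgCl, THF, 0 °C; aq. NH4Cl, crude; then 30% H2O2, KF, KHCO3, THF/MeOH, rt
Reagents that add atoms: (isopropoxydimethylsilyl)methylmagnesium chloride, CC(C)O[Si](C)(C)C[Mg]Cl; hydrogen peroxide, OO
Why: Nucleophilic hydroxymethylation: 1,2-addition of the silylmethyl Grignard reagent to the aldehyde, then Tamao oxidation of the C–Si bond, which does not touch isolated alkenes; the new carbinol centre is racemic and is destroyed in step 5.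

Step 5
Reactants: 8 (3Z)-3,7-dimethylocta-3,6-diene-1,2-diol
Product: 9 (3Z)-3,7-dimethyl-2-oxoocta-3,6-dienal
Conditions: (COCl)2, DMSO, CH2Cl2, −78 °C; Et3N, −78 to −30 °C; pH 7 buffer; used without storage
Reagents that add atoms: none
Why: Double Swern oxidation of a 1,2-diol to the 1,2-dicarbonyl compound; activated DMSO avoids the glycol cleavage that periodinane or high-valent metal oxidants can cause, and the cold buffered quench limits base-induced isomerisation of the Z enone and the skipped diene.

Step 6
Reactants: 9 (3Z)-3,7-dimethyl-2-oxoocta-3,6-dienal
Product: 10 (5S,6S)-6-hydroxy-2-methyl-5-(prop-1-en-2-yl)cyclohex-2-en-1-one (trans-6-hydroxycarvone)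
Conditions: Cu(OTf)2 (10 mol %), 2,2'-(propane-2,2-diyl)bis[(4R)-4-phenyl-4,5-dihydro-1,3-oxazole] (11 mol %), 4 Å MS, CH2Cl2, −40 to 0 °C, slow addition of 9
Reagents that add atoms: none
Why: The s-cis 1,2-dicarbonyl unit of 9 binds the bis(oxazoline) complex of Cu(OTf)2 (divalent copper) through both oxygens, which activates the aldehyde; the CH carbon of the trisubstituted alkene then bonds to the aldehyde carbon while a hydrogen of the methyl group trans to the tether passes to oxygen in a concerted six-centre array, so the alkene reappears as the isopropenyl group. The closest known reaction type is the bis(oxazoline)–copper-catalysed carbonyl-ene reaction of chelating 1,2-dicarbonyl enophiles (glyoxylates between two molecules, unsaturated 2-oxo esters within one molecule), combined with the citronellal-to-isopulegol type 1 closure. The ring closes in a 6-exo-trig sense at the aldehyde, and the Z enone already holds four of the six ring atoms coplanar with the two termini cis. The carbinol centre (C6 of 10) is set by the ligand, whose phenyl groups cover one face of the flat copper chelate so that the tethered alkene reaches the aldehyde from the open face. The neighbouring centre (C5 of 10) follows from the transition-state geometry: chelation keeps the C–O bond in the plane of the enone, where it becomes equatorial, and the isopropylidene terminus takes the pseudo-equatorial position away from the ring with its trans methyl hydrogen next to oxygen, which gives the trans product. Closure on the ketone is excluded because it would need a five-membered ring containing the Z alkene and because the ketone is the weaker electrophile. The uncatalysed closure of this very electrophilic aldehyde is the competitor for enantioselectivity and is held back by low temperature and slow addition, while the molecular sieves return any hydrate to the free aldehyde. The trans isomer is also the more stable one at this enolisable carbinol, so a minor cis product should converge on 10.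

Step 7
Reactants: 10 (5S,6S)-6-hydroxy-2-methyl-5-(prop-1-en-2-yl)cyclohex-2-en-1-one; 11 (2E)-2-methylbut-2-enoic acid (tiglic acid)
Product: 12 (1S,6S)-3-methyl-2-oxo-6-(prop-1-en-2-yl)cyclohex-3-en-1-yl (2E)-2-methylbut-2-enoate
Conditions: EDC·HCl, 4-(dimethylamino)pyridine (cat.), CH2Cl2, 0 °C to rt
Reagents that add atoms: none
Why: Steglich esterification; the carbodiimide-activated acid is passed to the secondary hydroxyl through the acylpyridinium ion under conditions too mild to epimerise the alpha-ketol centre, and the E tiglate is the stable alkene geometry.

Step 8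
Reactants: 12 (1S,6S)-3-methyl-2-oxo-6-(prop-1-en-2-yl)cyclohex-3-en-1-yl (2E)-2-methylbut-2-enoate
Product: 13 (1S,2S,6S)-2-hydroxy-3-methyl-6-(prop-1-en-2-yl)cyclohex-3-en-1-yl (2E)-2-methylbut-2-enoate
Conditions: NaBH4, CeCl3·7H2O, MeOH, −78 °C; pH 7 buffer
Reagents that add atoms: none
Why: Luche 1,2-reduction; axial hydride delivery to the half-chair with both substituents equatorial gives the equatorial carbinol, cis to the isopropenyl group and trans to the ester, the same sense in which carvone gives cis-carveol. The cold neutral work-up is meant to prevent conjugate reduction and a shift of the tiglate to the new hydroxyl.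

Step 9
Reactants: 13 (1S,2S,6S)-2-hydroxy-3-methyl-6-(prop-1-en-2-yl)cyclohex-3-en-1-yl (2E)-2-methylbut-2-enoate
Product: 14 (1R,2R,3S,4S,6S)-2-hydroxy-1-methyl-4-(prop-1-en-2-yl)-7-oxabicyclo[4.1.0]heptan-3-yl (2E)-2-methylbut-2-enoate
Conditions: VO(acac)2 (cat.), t-BuOOH, CH2Cl2, 0 °C to rt
Reagents that add atoms: tert-butyl hydroperoxide, CC(C)(C)OO
Why: Hydroxyl-directed epoxidation; the vanadium alkoxide of the allylic alcohol delivers the peroxide oxygen to the alkene face syn to C–OH, which sets both epoxide carbons cis to the hydroxyl and hence cis to the isopropenyl group. The remote isopropenyl alkene and the electron-poor tiglate should not react.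

Step 10
Reactants: 14 (1R,2R,3S,4S,6S)-2-hydroxy-1-methyl-4-(prop-1-en-2-yl)-7-oxabicyclo[4.1.0]heptan-3-yl (2E)-2-methylbut-2-enoate
Product: 16 (1R,2R,3S,4S,6S)-2-hydroxy-1-methyl-4-(3-oxoprop-1-en-2-yl)-7-oxabicyclo[4.1.0]heptan-3-yl (2E)-2-methylbut-2-enoate, via allylic alcohol 15 (not isolated)
Conditions: SeO2 (cat.), t-BuOOH, CH2Cl2, rt; crude, then MnO2, CH2Cl2, rt
Reagents that add atoms: selenium dioxide, O=[Se]=O (oxygen carrier); tert-butyl hydroperoxide, CC(C)(C)OO (oxygen source)
Why: SeO2 allylic oxidation (ene reaction, then 2,3-sigmatropic shift) on the only electron-rich alkene; hydrogen abstraction from the methyl group is preferred over the hindered ring methine next to the acyloxy carbon. MnO2 then takes the primary allylic alcohol 15 to the enal without touching the saturated secondary carbinol.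

Step 11
Reactants: 17 2-methylbut-3-yn-2-ol
Product: 19 (3E)-4-iodo-2-methylbut-3-en-2-ol, via E-alkenylstannane 18 (not isolated)
Conditions: Bu3SnH, PdCl2(PPh3)2 (cat.), THF, rt; then I2, 0 °C
Reagents that add atoms: iodine, II
Why: Palladium-catalysed syn hydrostannation of a terminal alkyne places tin on the terminal carbon, away from the bulky tertiary carbinol, to give the E stannane; iododestannylation then proceeds with retention of geometry.

Step 12
Reactants: 16 (1R,2R,3S,4S,6S)-2-hydroxy-1-methyl-4-(3-oxoprop-1-en-2-yl)-7-oxabicyclo[4.1.0]heptan-3-yl (2E)-2-methylbut-2-enoate; 19 (3E)-4-iodo-2-methylbut-3-en-2-ol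
Product: 20 (1R,2R,3S,4S,6S)-4-[(4E)-3,6-dihydroxy-6-methylhepta-1,4-dien-2-yl]-2-hydroxy-1-methyl-7-oxabicyclo[4.1.0]heptan-3-yl (2E)-2-methylbut-2-enoate (both epimers at the chain carbinol)
Conditions: CrCl2 (excess), NiCl2 (cat.), DMF, rt
Reagents that add atoms: none
Why: Nozaki–Hiyama–Kishi reaction; the nickel-derived alkenyl group is passed to chromium, and the resulting alkenylchromium reagent (trivalent chromium) adds to aldehydes only, with retention of the E geometry and tolerance of ester, epoxide and free hydroxyl groups. The new carbinol centre forms as a mixture, which does not matter because it is oxidised in step 13.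

Step 13
Reactants: 20 (1R,2R,3S,4S,6S)-4-[(4E)-3,6-dihydroxy-6-methylhepta-1,4-dien-2-yl]-2-hydroxy-1-methyl-7-oxabicyclo[4.1.0]heptan-3-yl (2E)-2-methylbut-2-enoate
Product: 21 (1S,3S,4S,6S)-4-[(4E)-6-hydroxy-6-methyl-3-oxohepta-1,4-dien-2-yl]-1-methyl-2-oxo-7-oxabicyclo[4.1.0]heptan-3-yl (2E)-2-methylbut-2-enoate (the target, CNP0263368.1)
Conditions: Dess–Martin periodinane, NaHCO3, CH2Cl2, 0 °C to rt
Reagents that add atoms: none
Why: Dess–Martin oxidation of both secondary carbinols forms the epoxy ketone and the cross-conjugated dienone together; the tertiary alcohol cannot be oxidised, and the buffered neutral medium should spare the epoxide, the dienone and the configuration at the ester-bearing carbon.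

## Compound list

1 | 5-bromo-2-methylpent-2-ene | CC(C)=CCCBr | starting material
2 | (4-methylpent-3-en-1-yl)triphenylphosphonium bromide | CC(C)=CCC[P+](c1ccccc1)(c1ccccc1)c1ccccc1.[Br-] | intermediate
3 | 1,1-dimethoxypropan-2-one | CC(=O)C(OC)OC | starting material
4 | (4-methylpent-3-en-1-ylidene)triphenylphosphorane (ylide) | CC(C)=CCC=P(c1ccccc1)(c1ccccc1)c1ccccc1 | intermediate
5 | (2Z)-1,1-dimethoxy-2,6-dimethylhepta-2,5-diene | COC(OC)/C(C)=C\CC=C(C)C | intermediate
6 | (2Z)-2,6-dimethylhepta-2,5-dienal | O=C/C(C)=C\CC=C(C)C | intermediate
7 | (3Z)-1-[dimethyl(propan-2-yloxy)silyl]-3,7-dimethylocta-3,6-dien-2-ol (racemic) | CC(C)O[Si](C)(C)CC(O)/C(C)=C\CC=C(C)C | intermediate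
8 | (3Z)-3,7-dimethylocta-3,6-diene-1,2-diol (racemic) | OCC(O)/C(C)=C\CC=C(C)C | intermediate
9 | (3Z)-3,7-dimethyl-2-oxoocta-3,6-dienal | O=CC(=O)/C(C)=C\CC=C(C)C | intermediate
10 | (5S,6S)-6-hydroxy-2-methyl-5-(prop-1-en-2-yl)cyclohex-2-en-1-one | C=C(C)[C@@H]1CC=C(C)C(=O)[C@H]1O | intermediate
11 | (2E)-2-methylbut-2-enoic acid (tiglic acid) | C/C=C(\C)C(=O)O | starting material
12 | (1S,6S)-3-methyl-2-oxo-6-(prop-1-en-2-yl)cyclohex-3-en-1-yl (2E)-2-methylbut-2-enoate | C=C(C)[C@@H]1CC=C(C)C(=O)[C@H]1OC(=O)/C(C)=C/C | intermediate
13 | (1S,2S,6S)-2-hydroxy-3-methyl-6-(prop-1-en-2-yl)cyclohex-3-en-1-yl (2E)-2-methylbut-2-enoate | C=C(C)[C@@H]1CC=C(C)[C@H](O)[C@H]1OC(=O)/C(C)=C/C | intermediate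
14 | (1R,2R,3S,4S,6S)-2-hydroxy-1-methyl-4-(prop-1-en-2-yl)-7-oxabicyclo[4.1.0]heptan-3-yl (2E)-2-methylbut-2-enoate | C=C(C)[C@@H]1C[C@@H]2O[C@]2(C)[C@H](O)[C@H]1OC(=O)/C(C)=C/C | intermediate
15 | (1R,2R,3S,4S,6S)-2-hydroxy-4-(3-hydroxyprop-1-en-2-yl)-1-methyl-7-oxabicyclo[4.1.0]heptan-3-yl (2E)-2-methylbut-2-enoate | C=C(CO)[C@@H]1C[C@@H]2O[C@]2(C)[C@H](O)[C@H]1OC(=O)/C(C)=C/C | intermediate
16 | (1R,2R,3S,4S,6S)-2-hydroxy-1-methyl-4-(3-oxoprop-1-en-2-yl)-7-oxabicyclo[4.1.0]heptan-3-yl (2E)-2-methylbut-2-enoate | C=C(C=O)[C@@H]1C[C@@H]2O[C@]2(C)[C@H](O)[C@H]1OC(=O)/C(C)=C/C | intermediate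
17 | 2-methylbut-3-yn-2-ol | CC(C)(O)C#C | starting material
18 | (3E)-2-methyl-4-(tributylstannyl)but-3-en-2-ol | CCCC[Sn](CCCC)(CCCC)/C=C/C(C)(C)O | intermediate
19 | (3E)-4-iodo-2-methylbut-3-en-2-ol | CC(C)(O)/C=C/I | intermediate
20 | (1R,2R,3S,4S,6S)-4-[(4E)-3,6-dihydroxy-6-methylhepta-1,4-dien-2-yl]-2-hydroxy-1-methyl-7-oxabicyclo[4.1.0]heptan-3-yl (2E)-2-methylbut-2-enoate (both chain-carbinol epimers) | C=C(C(O)/C=C/C(C)(C)O)[C@@H]1C[C@@H]2O[C@]2(C)[C@H](O)[C@H]1OC(=O)/C(C)=C/C | intermediate
21 | (1S,3S,4S,6S)-4-[(4E)-6-hydroxy-6-methyl-3-oxohepta-1,4-dien-2-yl]-1-methyl-2-oxo-7-oxabicyclo[4.1.0]heptan-3-yl (2E)-2-methylbut-2-enoate | C=C(C(=O)/C=C/C(C)(C)O)[C@@H]1C[C@@H]2O[C@]2(C)C(=O)[C@H]1OC(=O)/C(C)=C/C | target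

## Step count and least certain steps

Total step count: 13. Longest linear sequence: 12 steps (steps 1–10, 12 and 13, from bromide 1); step 11 is a one-step branch.

**Step 6 (key step).** The most likely failure is poor enantioface discrimination, because the 2-oxoaldehyde is electrophilic enough to close without the catalyst, or because hydrate water occupies the copper. A stepwise cationic closure that scrambles the position of the side-chain alkene is a second danger. Fallback: enantiocontrol by resolution instead of by catalyst. Setting out from 9, the closure is run with Me2AlCl in CH2Cl2 at −78 °C, which should give the racemic trans product, that is 10 together with (5R,6R)-6-hydroxy-2-methyl-5-(prop-1-en-2-yl)cyclohex-2-en-1-one F1. F1 is removed by preparative chromatography on a chiral stationary phase (cellulose tris(3,5-dimethylphenylcarbamate)), and the route is rejoined at 10. Which fraction is 10 can be settled against a reference sample, for which Rubottom oxidation of (R)-(−)-carvone should give the same (5S,6S) compound.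

**Step 3.** Acid can isomerise the Z enal to the E enal during acetal hydrolysis, and the E isomer cannot cyclise. Fallback: reach the aldehyde by a neutral oxidation instead of by hydrolysis. Setting out from salt 2 (through ylide 4), the Wittig reaction is run with 1-[(tert-butyldimethylsilyl)oxy]propan-2-one to give tert-butyl{[(2Z)-2,6-dimethylhepta-2,5-dien-1-yl]oxy}dimethylsilane F2. Bu4NF then frees (2Z)-2,6-dimethylhepta-2,5-dien-1-ol F3, and MnO2 in CH2Cl2 oxidises it to 6, where the route is rejoined.

**Step 5.** The amine base can isomerise the Z enone or move the skipped diene into conjugation through the doubly allylic CH2, and the product can hydrate or oligomerise on work-up. Fallback: carry the aldehyde carbon in masked form and release it by hydrolysis. Setting out from 6, 2-lithio-1,3-dithiane is added to give (2Z)-1-(1,3-dithian-2-yl)-2,6-dimethylhepta-2,5-dien-1-ol F4. MnO2 gives (2Z)-1-(1,3-dithian-2-yl)-2,6-dimethylhepta-2,5-dien-1-one F5, and MeI with CaCO3 in aqueous MeCN unmasks the aldehyde, returning to the route at 9.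

**Step 10.** The oxidation may go to the ring methine instead of the methyl group, the seleninic acid formed may open the epoxide, and over-oxidation is possible. Fallback: put a leaving group on the methyl carbon first. Setting out from 14, ene-type chlorination with Ca(OCl)2 and solid CO2 in CH2Cl2/water at 0 °C should give (1R,2R,3S,4S,6S)-4-(3-chloroprop-1-en-2-yl)-2-hydroxy-1-methyl-7-oxabicyclo[4.1.0]heptan-3-yl (2E)-2-methylbut-2-enoate F6. Ganem oxidation of F6 with trimethylamine N-oxide in DMSO gives 16, where the route is rejoined.

**Step 12.** The alkenylchromium reagent may be protonated by the two free hydroxyls, the alpha-methylene aldehyde may polymerise, and chromium salts may open the epoxide. Fallback: a zinc-based alkenyl transfer straight from the alkyne. Setting out from 17 (and 16), the alkynol is silylated to trimethyl[(2-methylbut-3-yn-2-yl)oxy]silane F7. Hydrozirconation with Cp2Zr(H)Cl, transmetalation with Me2Zn and addition to 16 give the trimethylsilyl ether of 20 at the tertiary hydroxyl F8. Citric acid in methanol removes the silyl group and returns to the route at 20.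

## Further compounds

F1 | step 6 | (5R,6R)-6-hydroxy-2-methyl-5-(prop-1-en-2-yl)cyclohex-2-en-1-one (enantiomer of 10) | C=C(C)[C@H]1CC=C(C)C(=O)[C@@H]1O
F2 | step 3 | tert-butyl{[(2Z)-2,6-dimethylhepta-2,5-dien-1-yl]oxy}dimethylsilane | CC(C)=CC/C=C(/C)CO[Si](C)(C)C(C)(C)C
F3 | step 3 | (2Z)-2,6-dimethylhepta-2,5-dien-1-ol | CC(C)=CC/C=C(/C)CO
F4 | step 5 | (2Z)-1-(1,3-dithian-2-yl)-2,6-dimethylhepta-2,5-dien-1-ol (racemic) | CC(C)=CC/C=C(/C)C(O)C1SCCCS1
F5 | step 5 | (2Z)-1-(1,3-dithian-2-yl)-2,6-dimethylhepta-2,5-dien-1-one | CC(C)=CC/C=C(/C)C(=O)C1SCCCS1
F6 | step 10 | (1R,2R,3S,4S,6S)-4-(3-chloroprop-1-en-2-yl)-2-hydroxy-1-methyl-7-oxabicyclo[4.1.0]heptan-3-yl (2E)-2-methylbut-2-enoate | C=C(CCl)[C@@H]1C[C@@H]2O[C@]2(C)[C@H](O)[C@H]1OC(=O)/C(C)=C/C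
F7 | step 12 | trimethyl[(2-methylbut-3-yn-2-yl)oxy]silane | C#CC(C)(C)O[Si](C)(C)C
F8 | step 12 | trimethylsilyl ether of 20 at the tertiary hydroxyl (both chain-carbinol epimers) | C=C(C(O)/C=C/C(C)(C)O[Si](C)(C)C)[C@@H]1C[C@@H]2O[C@]2(C)[C@H](O)[C@H]1OC(=O)/C(C)=C/C
A1 | alternative 1 | C3 triethylsilyl ether of the C3 alcohol corresponding to 21 (silyloxy group cis to the epoxide) | C=C(C(=O)/C=C/C(C)(C)O)[C@@H]1C[C@@H]2O[C@]2(C)[C@H](O[Si](CC)(CC)CC)[C@H]1OC(=O)/C(C)=C/C
A2 | alternative 1 | C1' alkenyl triflate of the same ring (1-(trifluoromethylsulfonyloxy)ethenyl group at C1) | C=C(OS(=O)(=O)C(F)(F)F)[C@@H]1C[C@@H]2O[C@]2(C)[C@H](O[Si](CC)(CC)CC)[C@H]1OC(=O)/C(C)=C/C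
A3 | alternative 2 | endo cycloadduct: 2-acetyl-1-(1-bromoethenyl)-4-methyl-3-(tert-butyldimethylsilyloxy)cyclohex-4-ene in target numbering (acetyl cis to silyloxy, trans to bromoethenyl) | C=C(Br)[C@@H]1CC=C(C)[C@@H](O[Si](C)(C)C(C)(C)C)[C@H]1C(C)=O
A4 | alternative 2 | (3E)-5-bromohexa-3,5-dien-2-one | CC(=O)/C=C/C(Br)=C
A5 | alternative 2 | tert-butyl{[(1E)-2-methylbuta-1,3-dien-1-yl]oxy}dimethylsilane | C=C/C(C)=C/O[Si](C)(C)C(C)(C)C
A6 | alternative 3 | cyclohex-2-enol with C3–OH cis to the C1 substituent and trans to the C2 tiglate, C1 substituent 3-[(4-methoxyphenyl)methoxy]prop-1-en-2-yl | C=C(COCc1ccc(OC)cc1)[C@@H]1CC=C(C)[C@H](O)[C@H]1OC(=O)/C(C)=C/C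
A7 | alternative 3 | (2S,3S,5Z)-6-iodo-3-{3-[(4-methoxyphenyl)methoxy]prop-1-en-2-yl}-1-oxohept-5-en-2-yl (2E)-2-methylbut-2-enoate | C=C(COCc1ccc(OC)cc1)[C@H](C/C=C(/C)I)[C@H](OC(=O)/C(C)=C/C)C=O
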